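**Assumption:** the SMILES is taken literally, i.e. the cis‑fused decalin (5β‑H cis to the 10β‑CH3), 7β‑OH, 8α‑OAc, 9α‑O, 13S = (5R,7R,8R,9S,10S,13S). Labdane numbering is used for all intermediates (β = face of the C10 methyl).

**Retrosynthetic overview**
1. 23 ⇐ 20: the C13–O bond is closed last by 5‑exo attack of the 9α‑alkoxy radical on the 3‑furyl ring, which turns the furan into the dihydrofuran.
2. 20 ⇐ 17 ⇐ 16 ⇐ 15: 7β‑OH/8α‑OAc come from a 7β,8β‑epoxide opened by the neighbouring 9α‑acetate; C9 comes from addition of 2‑(3‑furyl)ethyllithium to enone 7.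
3. Key disconnection C4–C5: a tertiary radical (Fe–H HAT on 5‑bromo‑2‑methylpent‑2‑ene) adds to the chiral p‑quinone monoketal 3; ring A is then closed by enolate alkylation (C1–C10) and angular methylation.
4. 3 ⇐ o‑cresol by oxidative dearomatization; the (S,S)‑hydrobenzoin ketal is both the C6 protecting group and the stereocontrol element.
5. Ring order: B (from the arene) → A → spiro THF/dihydrofuran pair (last step).

**Route**

Step 1
Reactants: 1 2-methylphenol (o-cresol)
Product: 2 4,4-dimethoxy-2-methylcyclohexa-2,5-dien-1-one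
Conditions: PhI(OAc)2 (2.2 equiv), MeOH, 0 °C → rt
Reagents that add atoms: methanol, CO
Why: PhI(OAc)2 oxidative dearomatization of a para‑unsubstituted phenol (Pelter‑type); the phenoxenium ion is trapped twice at the para position by MeOH to give the p‑quinone monoketal, and no stereocentre is formed.

Step 2
Reactants: 2 4,4-dimethoxy-2-methylcyclohexa-2,5-dien-1-one
Product: 3 (2S,3S)-7-methyl-2,3-diphenyl-1,4-dioxaspiro[4.5]deca-6,9-dien-8-one
Conditions: (S,S)-hydrobenzoin (1.2 equiv), PPTS (10 mol %), benzene, 4 Å MS, 50 °C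
Reagents that add atoms: (1S,2S)-1,2-diphenylethane-1,2-diol, O[C@@H](c1ccccc1)[C@@H](O)c1ccccc1
Why: Acid‑catalysed transketalization driven by removal of MeOH; the C2‑symmetric diol gives a single ketal in which each phenyl group covers one face of one enone arm.

Step 3 (key step)
Reactants: 3 (2S,3S)-7-methyl-2,3-diphenyl-1,4-dioxaspiro[4.5]deca-6,9-dien-8-one; 4 5-bromo-2-methylpent-2-ene (3 equiv)
Product: 5 (2S,3S,10S)-10-(5-bromo-2-methylpentan-2-yl)-7-methyl-2,3-diphenyl-1,4-dioxaspiro[4.5]dec-6-en-8-one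
Conditions: Fe(acac)3 (30 mol %), PhSiH3 (2.5 equiv), EtOH/(CH2OH)2, 60 °C
Reagents that add atoms: none
Why: Mukaiyama‑type MHAT from an iron hydride to the trisubstituted alkene gives the tertiary radical, which adds (Giese/reductive olefin coupling) to the β‑carbon of the unsubstituted, more electrophilic enone arm anti to the phenyl group that flanks it, forging the congested C4–C5 bond and setting C5 (H β), after which the α‑keto radical is reduced and protonated.

Step 4
Reactants: 5 (2S,3S,10S)-10-(5-bromo-2-methylpentan-2-yl)-7-methyl-2,3-diphenyl-1,4-dioxaspiro[4.5]dec-6-en-8-one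
Product: 7 cis-fused 4,4,8,10β-tetramethyl-5β-H-decal-7-ene-6,9-dione 6-[(1S,2S)-1,2-diphenylethylene ketal], via des-methyl cis-decalin enone 6 (not isolated)
Conditions: LDA (1.1 equiv), THF/DMPU, −78 → 0 °C; then LDA (1.3 equiv), −78 °C; MeI, −78 → 0 °C
Reagents that add atoms: iodomethane, CI
Why: The kinetic α′‑enolate closes ring A by 6‑exo‑tet intramolecular alkylation (C10–C1), and a second enolization/angular methylation takes MeI on the convex face anti to the C4 quaternary carbon on C5, giving the cis‑fused decalin and setting C10 (CH3 β, cis to H‑5).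

Step 5
Reactants: 8 3-bromofuran; 9 oxirane
Product: 11 2-(furan-3-yl)ethan-1-ol, via furan-3-yllithium 10 (not isolated)
Conditions: n-BuLi, THF, −78 °C; oxirane, BF3·OEt2, −78 °C; aq. NaHCO3
Reagents that add atoms: none
Why: Br/Li exchange at −78 °C (no 3→2 lithium migration) followed by BF3‑assisted SN2 opening of the epoxide.

Step 6
Reactants: 11 2-(furan-3-yl)ethan-1-ol
Product: 12 3-(2-iodoethyl)furan
Conditions: PPh3, imidazole, I2, CH2Cl2, 0 °C
Reagents that add atoms: iodine, II
Why: Appel/Garegg–Samuelsson iodination by SN2 displacement of the alkoxyphosphonium ion under non‑acidic conditions that spare the furan.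

Step 7
Reactants: 7 cis-fused 4,4,8,10β-tetramethyl-5β-H-decal-7-ene-6,9-dione 6-[(1S,2S)-1,2-diphenylethylene ketal]; 12 3-(2-iodoethyl)furan
Product: 15 9α-acetoxy-15,16-epoxy-5β-labda-7,13(16),14-trien-6-one (1S,2S)-1,2-diphenylethylene ketal, via 2-(furan-3-yl)ethyllithium 13 (not isolated), via lithium 9α-alkoxide 14 (not isolated)
Conditions: 12, t-BuLi (2 equiv per iodide), Et2O, −78 °C; add 7 in THF, −78 → −30 °C; Ac2O, DMAP (cat.), −30 °C → rt
Reagents that add atoms: acetic anhydride, CC(=O)OC(C)=O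
Why: I/Li exchange and 1,2‑addition to the hindered enone, which has no α‑hydrogen, from the convex β face (the α face is blocked by the pseudo‑axial C4 carbon 1,3 to the carbonyl) sets C9 (O α, C11 β), and the tertiary alkoxide is O‑acetylated in situ.

Step 8
Reactants: 15 9α-acetoxy-15,16-epoxy-5β-labda-7,13(16),14-trien-6-one (1S,2S)-1,2-diphenylethylene ketal
Product: 16 9α-acetoxy-15,16-epoxy-5β-labda-7,13(16),14-trien-6-one
Conditions: 1 M aq. HCl/THF (1:3), rt
Reagents that add atoms: water, O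
Why: Hydrolysis of the allylic ketal through its conjugated oxocarbenium ion releases the C6 ketone and the auxiliary; the stereocentres are untouched because H‑5, flanked by two quaternary carbons, enolizes slowly.

Step 9
Reactants: 16 9α-acetoxy-15,16-epoxy-5β-labda-7,13(16),14-trien-6-one
Product: 17 9α-acetoxy-7β,8β:15,16-diepoxy-5β-labda-13(16),14-dien-6-one
Conditions: t-BuOOH (3 equiv), DBU (1.5 equiv), CH2Cl2, 0 °C → rt
Reagents that add atoms: tert-butyl hydroperoxide, CC(C)(C)OO
Why: Weitz–Scheffer nucleophilic epoxidation in which t‑BuOO− adds to C8 anti to the γ‑acetoxy group and from the convex β face, so ring closure gives the 7β,8β‑epoxide and sets the C7–O bond (β); the furan is inert to the nucleophilic oxidant.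

Step 10
Reactants: 17 9α-acetoxy-7β,8β:15,16-diepoxy-5β-labda-13(16),14-dien-6-one
Product: 20 8α-acetoxy-15,16-epoxy-7β,9α-dihydroxy-5β-labda-13(16),14-dien-6-one, via 8α,9α-acetoxonium ion 18 (not isolated), via hemi-orthoester 19 (not isolated)
Conditions: TsOH·H2O (20 mol %), THF/H2O (10:1), 0 °C → rt
Reagents that add atoms: water, O
Why: The protonated epoxide is opened at the tertiary C8 with inversion by the carbonyl oxygen of the anti‑periplanar 9α‑acetate (neighbouring‑group participation, trans‑diaxial Fürst–Plattner opening) to a cis‑fused 1,3‑dioxolan‑2‑ylium ion, and hydration and collapse of the hemi‑orthoester to the axial, less hindered ester give 8α‑OAc/9α‑OH, setting C8 (OAc α, CH3 β) next to the 7β‑OH.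

Step 11
Reactants: 20 8α-acetoxy-15,16-epoxy-7β,9α-dihydroxy-5β-labda-13(16),14-dien-6-one
Product: 23 (13S)-8α-acetoxy-9α,13:15,16-diepoxy-7β-hydroxy-5β-labd-14-en-6-one, via 7-O-TMS ether 21 (not isolated), via 7-O-TMS spiro ether 22 (not isolated)
Conditions: 1-(trimethylsilyl)imidazole (1.1 equiv), CH2Cl2, 0 °C, evaporate; [Ir(dF(CF3)ppy)2(5,5′-d(CF3)bpy)]PF6 (2 mol %), Bu4P+ (PhO)2PO2− (20 mol %), 2,4,6-triisopropylbenzenethiol (30 mol %), PhCF3, blue LEDs, rt; then K2CO3 (cat.), MeOH, 0 °C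
Reagents that add atoms: none
Why: Proposed new method: PCET activation of the tertiary 9α‑O–H (excited Ir(III)/phosphate) gives the alkoxy radical, which closes 5‑exo onto C13 of the electron‑rich furan (electrophilic O‑radical, dearomative; C14=C15 is left as the enol ether), and the α‑oxy C16 radical is reduced by thiol HAT, so the contra‑thermodynamic spiro ether is trapped without acid; the closest known reaction is the Knowles PCET hydroetherification of alkenols; C13 is formed under substrate control with little intrinsic bias, so the 13S epimer is separated and the 13R epimer is returned to 20 by trace acid, while the transient TMS ether keeps the 7‑OH from forming a fragmenting alkoxy radical.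

**Compound list**
1 | 2-methylphenol (o-cresol) | Cc1ccccc1O | starting material
2 | 4,4-dimethoxy-2-methylcyclohexa-2,5-dien-1-one | COC1(OC)C=CC(=O)C(C)=C1 | intermediate
3 | (2S,3S)-7-methyl-2,3-diphenyl-1,4-dioxaspiro[4.5]deca-6,9-dien-8-one | CC1=CC2(C=CC1=O)O[C@@H](c3ccccc3)[C@H](c4ccccc4)O2 | intermediate
4 | 5-bromo-2-methylpent-2-ene | CC(C)=CCCBr | starting material
5 | (2S,3S,10S)-10-(5-bromo-2-methylpentan-2-yl)-7-methyl-2,3-diphenyl-1,4-dioxaspiro[4.5]dec-6-en-8-one | CC1=CC2(O[C@@H](c3ccccc3)[C@H](c4ccccc4)O2)[C@H](C(C)(C)CCCBr)CC1=O | intermediate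
6 | des-methyl cis-decalin enone: cis-fused 4,4,8-trimethyl-5β-H,10β-H-decal-7-ene-6,9-dione 6-[(1S,2S)-1,2-diphenylethylene ketal] | CC1=CC3(O[C@@H](c4ccccc4)[C@H](c5ccccc5)O3)[C@@H]2C(C)(C)CCC[C@@H]2C1=O | intermediate
7 | cis-fused 4,4,8,10β-tetramethyl-5β-H-decal-7-ene-6,9-dione 6-[(1S,2S)-1,2-diphenylethylene ketal] | CC1=CC3(O[C@@H](c4ccccc4)[C@H](c5ccccc5)O3)[C@@H]2C(C)(C)CCC[C@]2(C)C1=O | intermediate
8 | 3-bromofuran | Brc1ccoc1 | starting material
9 | oxirane | C1CO1 | starting material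
10 | furan-3-yllithium | [Li]c1ccoc1 | intermediate
11 | 2-(furan-3-yl)ethan-1-ol | OCCc1ccoc1 | intermediate
12 | 3-(2-iodoethyl)furan | ICCc1ccoc1 | intermediate
13 | 2-(furan-3-yl)ethyllithium | [Li]CCc1ccoc1 | intermediate
14 | lithium 9α-alkoxide of 15,16-epoxy-9α-hydroxy-5β-labda-7,13(16),14-trien-6-one (1S,2S)-1,2-diphenylethylene ketal | CC1=CC3(O[C@@H](c4ccccc4)[C@H](c5ccccc5)O3)[C@@H]2C(C)(C)CCC[C@]2(C)[C@@]1(O[Li])CCc1ccoc1 | intermediate
15 | 9α-acetoxy-15,16-epoxy-5β-labda-7,13(16),14-trien-6-one (1S,2S)-1,2-diphenylethylene ketal | CC1=CC3(O[C@@H](c4ccccc4)[C@H](c5ccccc5)O3)[C@@H]2C(C)(C)CCC[C@]2(C)[C@@]1(OC(C)=O)CCc1ccoc1 | intermediate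
16 | 9α-acetoxy-15,16-epoxy-5β-labda-7,13(16),14-trien-6-one | CC1=CC(=O)[C@@H]2C(C)(C)CCC[C@]2(C)[C@@]1(OC(C)=O)CCc1ccoc1 | intermediate
17 | 9α-acetoxy-7β,8β:15,16-diepoxy-5β-labda-13(16),14-dien-6-one | C[C@]12O[C@H]1C(=O)[C@@H]3C(C)(C)CCC[C@]3(C)[C@@]2(OC(C)=O)CCc1ccoc1 | intermediate
18 | 8α,9α-acetoxonium (2-methyl-1,3-dioxolan-2-ylium) ion of 15,16-epoxy-7β-hydroxy-5β-labda-13(16),14-dien-6-one | C[C+]1O[C@]2(C)[C@@H](O)C(=O)[C@@H]3C(C)(C)CCC[C@]3(C)[C@]2(CCc2ccoc2)O1 | intermediate
19 | 8α,9α-(1-hydroxyethylidene) hemi-orthoester of 15,16-epoxy-7β,8α,9α-trihydroxy-5β-labda-13(16),14-dien-6-one | CC1(O)O[C@]2(C)[C@@H](O)C(=O)[C@@H]3C(C)(C)CCC[C@]3(C)[C@]2(CCc2ccoc2)O1 | intermediate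
20 | 8α-acetoxy-15,16-epoxy-7β,9α-dihydroxy-5β-labda-13(16),14-dien-6-one | CC(=O)O[C@]1(C)[C@@H](O)C(=O)[C@@H]2C(C)(C)CCC[C@]2(C)[C@@]1(O)CCc1ccoc1 | intermediate
21 | 7-O-trimethylsilyl ether of 20 | CC(=O)O[C@]1(C)[C@@H](O[Si](C)(C)C)C(=O)[C@@H]2C(C)(C)CCC[C@]2(C)[C@@]1(O)CCc1ccoc1 | intermediate
22 | 7-O-trimethylsilyl ether of 23 | CC(=O)O[C@]1(C)[C@@H](O[Si](C)(C)C)C(=O)[C@@H]2C(C)(C)CCC[C@]2(C)[C@@]12CC[C@@]1(C=COC1)O2 | intermediate
23 | (13S)-8α-acetoxy-9α,13:15,16-diepoxy-7β-hydroxy-5β-labd-14-en-6-one | CC(=O)O[C@]1(C)[C@@H](O)C(=O)[C@@H]2C(C)(C)CCC[C@]2(C)[C@@]12CC[C@@]1(C=COC1)O2 | target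

**Totals**
Total step count: 11. Longest linear sequence: 9 steps (1 → 23 through steps 1–4 and 7–11); steps 5–6 make the side‑chain iodide.

**Steps most likely to fail, and fallbacks**

Step 3 is the most exposed. The tertiary radical has to choose the unsubstituted enone arm over the methyl‑bearing one, choose the face away from the phenyl group, and form a bond between a quaternary carbon and a CH that sits next to the spiro‑ketal carbon. The choice of (S,S)‑hydrobenzoin rests on a geometric model of the ketal; if the induction runs the other way, the (R,R)‑diol is used. The fallback removes the arm problem by making the acceptor C2‑symmetric; it sets out from 1 and comes back at 7. o‑Cresol 1 is ortho‑formylated (MgCl2, Et3N, paraformaldehyde) to 2-hydroxy-3-methylbenzaldehyde F1, which is hydrogenolysed (H2, Pd/C, AcOH) to 2,6-dimethylphenol F2. This is oxidized (PhI(OAc)2, MeOH) to 4,4-dimethoxy-2,6-dimethylcyclohexa-2,5-dien-1-one F3 and transketalized with (S,S)‑hydrobenzoin to (2S,3S)-7,9-dimethyl-2,3-diphenyl-1,4-dioxaspiro[4.5]deca-6,9-dien-8-one F4. The same Fe–H Giese addition of 4, now on two homotopic arms, gives (2S,3S,10S)-10-(5-bromo-2-methylpentan-2-yl)-7,9-dimethyl-2,3-diphenyl-1,4-dioxaspiro[4.5]dec-6-en-8-one F5, whose tertiary enolate (LDA) closes ring A directly onto the quaternary C10 to give 7.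

Step 9 asks a peroxide anion to attack a fully substituted β‑carbon next to the quaternary C9. The β‑face preference rests on the anti‑to‑acetoxy and convex‑face arguments only, and DBU could epimerize C5. The fallback installs the epoxide earlier, where the chiral ketal and the convex face reinforce each other; it sets out from 7 and comes back at 20. Enone 7 is epoxidized (t‑BuOOH, DBU) to the 7β,8β-epoxy-9-ketone ketal F6. Addition of 13 and quenching with Ac2O give the 9α-acetoxy-7β,8β-epoxy ketal F7; the addition must again come from the β face, now past the epoxide oxygen. Aqueous acid then hydrolyses the ketal and triggers the acetoxonium opening in one operation to give 20.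

Step 11 can fail by β‑scission of the congested tertiary alkoxy radical, by 6‑endo attack at C16, or by poor selectivity at C13. The fallback replaces the O‑radical addition by a polar dearomative cyclization followed by a radical reduction; it sets out from 20 and comes back at 23. N‑(Phenylseleno)phthalimide with 2,6‑lutidine at −78 °C selenenylates the furan at C16, and the resulting C13 cation is captured by the 9α‑OH to give the 16-phenylselanyl-9α,13:15,16-diepoxy-labd-14-ene F8. Bu3SnH with Et3B/air at −20 °C then cleaves the C–Se bond to give 23; C13 epimers are again separated.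

**Further compounds**
F1 | step 3 | 2-hydroxy-3-methylbenzaldehyde | Cc1cccc(C=O)c1O
F2 | step 3 | 2,6-dimethylphenol | Cc1cccc(C)c1O
F3 | step 3 | 4,4-dimethoxy-2,6-dimethylcyclohexa-2,5-dien-1-one | COC1(OC)C=C(C)C(=O)C(C)=C1
F4 | step 3 | (2S,3S)-7,9-dimethyl-2,3-diphenyl-1,4-dioxaspiro[4.5]deca-6,9-dien-8-one | CC1=CC2(C=C(C)C1=O)O[C@@H](c3ccccc3)[C@H](c4ccccc4)O2
F5 | step 3 | (2S,3S,10S)-10-(5-bromo-2-methylpentan-2-yl)-7,9-dimethyl-2,3-diphenyl-1,4-dioxaspiro[4.5]dec-6-en-8-one (C9 epimers) | CC1=CC2(O[C@@H](c3ccccc3)[C@H](c4ccccc4)O2)[C@H](C(C)(C)CCCBr)C(C)C1=O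
F6 | step 9 | cis-fused 7β,8β-epoxy-4,4,8,10β-tetramethyl-5β-H-decalin-6,9-dione 6-[(1S,2S)-1,2-diphenylethylene ketal] | C[C@]12O[C@H]1C3(O[C@@H](c4ccccc4)[C@H](c5ccccc5)O3)[C@@H]6C(C)(C)CCC[C@]6(C)C2=O
F7 | step 9 | 9α-acetoxy-7β,8β:15,16-diepoxy-5β-labda-13(16),14-dien-6-one (1S,2S)-1,2-diphenylethylene ketal | C[C@]12O[C@H]1C3(O[C@@H](c4ccccc4)[C@H](c5ccccc5)O3)[C@@H]6C(C)(C)CCC[C@]6(C)[C@@]2(OC(C)=O)CCc1ccoc1
F8 | step 11 | 8α-acetoxy-9α,13:15,16-diepoxy-7β-hydroxy-16-(phenylselanyl)-5β-labd-14-en-6-one | CC(=O)O[C@]1(C)[C@@H](O)C(=O)[C@@H]2C(C)(C)CCC[C@]2(C)[C@@]12CC[C@@]1(C=COC1[Se]c1ccccc1)O2
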